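**Retrosynthetic overview**
1. The strategy rests on the pseudo-meso heptane chain: the syn-diol unit C3(OH)–C4H2–C5(OH) carries a CH2CH2Ar arm on each side, and the two arms differ only in the arene. C2–C3–C4–C5–C6 therefore maps onto the five ring carbons of cis-cyclopent-4-ene-1,3-diol, and C1 and C7 are the benzylidene carbons of two styrenes.
2. Last operations: cleavage of a temporary O–Si–O bridge, preceded by one hydrogenation that saturates two C=C bonds and removes three benzyl ethers.
3. C1=C2 is made by cross-metathesis of a terminal vinyl group with 3,4-bis(benzyloxy)-5-methoxystyrene.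
4. C6=C7 and both stereocenters are made by catalytic enantioselective ring-opening cross-metathesis of the meso, silicon-bridged cyclopentenediol (a 2,4-dioxa-3-silabicyclo[3.2.1]oct-6-ene) with 4-benzyloxystyrene.
5. Ring order: both benzene rings are bought; the six-membered dioxasilinane is closed first as a bridge over the cyclopentene, the cyclopentene is opened in the key step, and the dioxasilinane is cleaved at the end.

Key step: step 3

Assumption: the sense of induction of the chiral ruthenium catalyst on this new substrate cannot be predicted with certainty, so the catalyst antipode specified is the one that places the aryl-bearing alkene on the carbinol carbon that becomes C5; both antipodes are accessible from (R,R)- or (S,S)-1,2-diphenylethylenediamine. Chain numbering: C1 is the benzylic carbon at the trioxygenated ring, C7 the benzylic carbon at the 4-hydroxyphenyl ring.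

**Step 1**
Reactants: 1 cis-cyclopent-4-ene-1,3-diol (meso, 1R,3S); 2 di-tert-butylsilyl bis(trifluoromethanesulfonate)
Product: 3 (1R,5S)-3,3-di-tert-butyl-2,4-dioxa-3-silabicyclo[3.2.1]oct-6-ene (meso)
Conditions: 2 (1.05 equiv) added slowly, 2,6-lutidine (2.5 equiv), CH2Cl2 (dilute), 0 °C to rt
Reagents that add atoms: di-tert-butylsilyl bis(trifluoromethanesulfonate) (2), CC(C)(C)[Si](OS(=O)(=O)C(F)(F)F)(OS(=O)(=O)C(F)(F)F)C(C)(C)C
Why: Standard silylene acetal formation in which the bis-triflate silylates one hydroxyl and the second Si–O bond closes intramolecularly across the cis-1,3-diol in its diaxial envelope conformer, the long Si–O bonds accommodating the bicyclo[3.2.1] frame; no stereocenter is touched and the mirror plane of 1 is kept.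

**Step 2**
Reactants: 4 4-benzyloxybenzaldehyde
Product: 5 4-benzyloxystyrene
Conditions: Ph3PCH3Br, KOtBu, THF, 0 °C to rt; product stored cold with a trace of BHT
Reagents that add atoms: methyltriphenylphosphonium bromide, C[P+](c1ccccc1)(c1ccccc1)c1ccccc1.[Br-]
Why: Wittig methylenation of a non-enolizable aryl aldehyde by the unstabilized ylide, to which the benzyl ether is inert.

**Step 3**
Reactants: 3 (1R,5S)-3,3-di-tert-butyl-2,4-dioxa-3-silabicyclo[3.2.1]oct-6-ene; 5 4-benzyloxystyrene
Product: 6 (4R,6S)-4-[(E)-2-(4-benzyloxyphenyl)ethenyl]-2,2-di-tert-butyl-6-ethenyl-1,3,2-dioxasilinane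
Conditions: 5 (5 equiv), chiral catalyst RuI(=CH-C6H4-2-OiPr)(L*) (5 mol %; L* = enantiopure C,O-chelating N-mesityl-N'-(2'-oxidobiphenyl-2-yl)-4,5-diphenylimidazolin-2-ylidene), THF, 22 to 40 °C, argon
Reagents that add atoms: 4-benzyloxystyrene (5), C=Cc1ccc(OCc2ccccc2)cc1
Why: Proposed new method: the chiral ruthenium 4-benzyloxybenzylidene generated from 5 should add [2+2] to the ring alkene of 3 from the face syn to the one-carbon bridge C8 (the O–Si(tBu)2–O bridge blocks the other face), and cycloreversion of the ruthenacyclobutane cleaves C6=C7 so that C7 carries the new C=CHAr bond, after which the ruthenium alkylidene left at C6 takes a methylene from a second molecule of 5 and returns the benzylidene, the net equation being 3 + 5 → 6 with no by-product. The closest known reaction type is the catalytic enantioselective ring-opening cross-metathesis of meso 8-oxabicyclo[3.2.1]oct-6-enes and their 8-aza analogues with styrenes, which gives cis-2,6-disubstituted pyrans and piperidines; here the bridging heteroatom is replaced by CH2 and the three-atom bridge is O–Si–O, which supplies the strain a plain cyclopentene lacks. No ring is closed: the carbocycle opens and the six-membered dioxasilinane carrying the syn-diol remains. No C–O bond is made or broken, so the cis relation of the two carbinol carbons comes from 1, and the absolute configuration is set only by the chiral ligand sphere, which must join the aryl-bearing carbene carbon to C7 (next to the R bridgehead C1) and leave the methylene on C6 (next to the S bridgehead C5). The step needs selection between the two enantiotopic alkene carbons, which the rigid mirror-symmetric bicycle presents cleanly to the catalyst, and it needs chemoselectivity against oligomerization and twofold styrene capping, which the excess of 5 and the low reactivity of the α-branched product alkenes should provide. The alkene geometry (E expected) is of no consequence because both alkenes are hydrogenated later.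

**Step 4**
Reactants: 7 3,4-dihydroxy-5-methoxybenzaldehyde (5-hydroxyvanillin); 8 benzyl bromide
Product: 9 3,4-bis(benzyloxy)-5-methoxybenzaldehyde
Conditions: 8 (2.4 equiv), K2CO3, DMF, 60 °C, argon
Reagents that add atoms: benzyl bromide (8), BrCc1ccccc1
Why: Williamson etherification of both phenols of an aldehyde without α-hydrogens, with the inert atmosphere protecting the catecholate from oxidation.

**Step 5**
Reactants: 9 3,4-bis(benzyloxy)-5-methoxybenzaldehyde
Product: 10 3,4-bis(benzyloxy)-5-methoxystyrene
Conditions: Ph3PCH3Br, KOtBu, THF, 0 °C to rt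
Reagents that add atoms: methyltriphenylphosphonium bromide, C[P+](c1ccccc1)(c1ccccc1)c1ccccc1.[Br-]
Why: Wittig methylenation of a non-enolizable aryl aldehyde, with the benzyl and methyl ethers inert to the ylide.

**Step 6**
Reactants: 6 (4R,6S)-4-[(E)-2-(4-benzyloxyphenyl)ethenyl]-2,2-di-tert-butyl-6-ethenyl-1,3,2-dioxasilinane; 10 3,4-bis(benzyloxy)-5-methoxystyrene
Product: 11 (4R,6S)-4-[(E)-2-(4-benzyloxyphenyl)ethenyl]-6-[(E)-2-(3,4-bis(benzyloxy)-5-methoxyphenyl)ethenyl]-2,2-di-tert-butyl-1,3,2-dioxasilinane
Conditions: 10 (3 equiv), second-generation Hoveyda–Grubbs catalyst RuCl2(=CH-C6H4-2-OiPr)(H2IMes) (5 mol %), CH2Cl2, 40 °C, argon sweep to remove ethylene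
Reagents that add atoms: 3,4-bis(benzyloxy)-5-methoxystyrene (10), COc1cc(C=C)cc(OCc2ccccc2)c1OCc1ccccc1
Why: Olefin cross-metathesis between the monosubstituted vinyl group of 6 and the styrene, driven by loss of ethylene and E-selective; the existing 1,2-disubstituted styryl alkene with its branched allylic carbon should react far more slowly than the terminal alkene, and the stereocenters are not involved.

**Step 7**
Reactants: 11 (4R,6S)-4-[(E)-2-(4-benzyloxyphenyl)ethenyl]-6-[(E)-2-(3,4-bis(benzyloxy)-5-methoxyphenyl)ethenyl]-2,2-di-tert-butyl-1,3,2-dioxasilinane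
Product: 12 (4S,6R)-2,2-di-tert-butyl-6-[2-(3,4-dihydroxy-5-methoxyphenyl)ethyl]-4-[2-(4-hydroxyphenyl)ethyl]-1,3,2-dioxasilinane
Conditions: H2 (1 atm), 10% Pd/C, EtOAc–EtOH, rt
Reagents that add atoms: none
Why: Heterogeneous catalytic hydrogenation saturates both alkenes and hydrogenolyses the three aryl benzyl ethers while the di-tert-butylsilylene survives the neutral medium and alkene saturation outpaces cleavage of the allylic C–O bonds, so both stereocenters are untouched (the change of both descriptors reflects only the CIP ranking of the saturated arms below the ring CH2).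

**Step 8**
Reactants: 12 (4S,6R)-2,2-di-tert-butyl-6-[2-(3,4-dihydroxy-5-methoxyphenyl)ethyl]-4-[2-(4-hydroxyphenyl)ethyl]-1,3,2-dioxasilinane
Product: 13 (3R,5S)-1-(3,4-dihydroxy-5-methoxyphenyl)-7-(4-hydroxyphenyl)heptane-3,5-diol (target CNP0291714.1)
Conditions: HF·pyridine, excess pyridine, THF, 0 °C to rt, argon; work-up with degassed solvents
Reagents that add atoms: none
Why: Fluoride-mediated cleavage of both Si–O bonds, driven by Si–F bond formation, under buffered mildly acidic conditions that spare the oxidation-prone 3-methoxycatechol unit; no stereocenter is involved.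

**Compound list**
1 | cis-cyclopent-4-ene-1,3-diol (meso, 1R,3S) | O[C@@H]1C=C[C@H](O)C1 | starting material
2 | di-tert-butylsilyl bis(trifluoromethanesulfonate) | CC(C)(C)[Si](OS(=O)(=O)C(F)(F)F)(OS(=O)(=O)C(F)(F)F)C(C)(C)C | starting material
3 | (1R,5S)-3,3-di-tert-butyl-2,4-dioxa-3-silabicyclo[3.2.1]oct-6-ene (meso) | CC(C)(C)[Si]1(C(C)(C)C)O[C@@H]2C=C[C@H](O1)C2 | intermediate
4 | 4-benzyloxybenzaldehyde | O=Cc1ccc(OCc2ccccc2)cc1 | starting material
5 | 4-benzyloxystyrene | C=Cc1ccc(OCc2ccccc2)cc1 | intermediate
6 | (4R,6S)-4-[(E)-2-(4-benzyloxyphenyl)ethenyl]-2,2-di-tert-butyl-6-ethenyl-1,3,2-dioxasilinane | C=C[C@@H]1C[C@H](/C=C/c2ccc(OCc3ccccc3)cc2)O[Si](C(C)(C)C)(C(C)(C)C)O1 | intermediate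
7 | 3,4-dihydroxy-5-methoxybenzaldehyde (5-hydroxyvanillin) | COc1cc(C=O)cc(O)c1O | starting material
8 | benzyl bromide | BrCc1ccccc1 | starting material
9 | 3,4-bis(benzyloxy)-5-methoxybenzaldehyde | COc1cc(C=O)cc(OCc2ccccc2)c1OCc1ccccc1 | intermediate
10 | 3,4-bis(benzyloxy)-5-methoxystyrene | COc1cc(C=C)cc(OCc2ccccc2)c1OCc1ccccc1 | intermediate
11 | (4R,6S)-4-[(E)-2-(4-benzyloxyphenyl)ethenyl]-6-[(E)-2-(3,4-bis(benzyloxy)-5-methoxyphenyl)ethenyl]-2,2-di-tert-butyl-1,3,2-dioxasilinane | COc1cc(/C=C/[C@@H]2C[C@H](/C=C/c3ccc(OCc4ccccc4)cc3)O[Si](C(C)(C)C)(C(C)(C)C)O2)cc(OCc2ccccc2)c1OCc1ccccc1 | intermediate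
12 | (4S,6R)-2,2-di-tert-butyl-6-[2-(3,4-dihydroxy-5-methoxyphenyl)ethyl]-4-[2-(4-hydroxyphenyl)ethyl]-1,3,2-dioxasilinane | COc1cc(CC[C@@H]2C[C@H](CCc3ccc(O)cc3)O[Si](C(C)(C)C)(C(C)(C)C)O2)cc(O)c1O | intermediate
13 | (3R,5S)-1-(3,4-dihydroxy-5-methoxyphenyl)-7-(4-hydroxyphenyl)heptane-3,5-diol | COc1cc(CC[C@@H](O)C[C@@H](O)CCc2ccc(O)cc2)cc(O)c1O | target

**Totals**
Total step count: 8. Longest linear sequence: 5 steps (steps 1, 3, 6, 7 and 8; the branches through steps 2 and 4–5 are equally long).

**Steps most likely to fail**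

Step 3 (proposed new method). The silicon-bridged cyclopentene may not be strained enough, so that ring opening is slow or reversible. The catalyst may discriminate poorly between the two enantiotopic alkene carbons. Oligomerization or twofold capping by the styrene may compete. The fallback uses known chemistry, sets out from 4 and comes back to the route at 6. Claisen–Schmidt condensation of 4 with acetone (aqueous NaOH, EtOH) gives (E)-4-[4-(benzyloxy)phenyl]but-3-en-2-one F1. Its diisopinocampheylboron enolate (Ipc2BCl, Et3N, Et2O, −78 °C; the Ipc2BCl enantiomer chosen for the S carbinol) adds to acrolein in an enantioselective methyl ketone aldol reaction to give (1E,5S)-1-[4-(benzyloxy)phenyl]-5-hydroxyhepta-1,6-dien-3-one F2. Narasaka–Prasad reduction (Et2BOMe, NaBH4, THF–MeOH, −78 °C) delivers hydride to the boron chelate and gives the syn-diol (1E,3R,5S)-1-[4-(benzyloxy)phenyl]hepta-1,6-diene-3,5-diol F3, whose optical purity can be raised by crystallization if needed. Silylene formation with 2 and 2,6-lutidine in CH2Cl2 then gives 6.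

Step 6. The aryl group at the existing styryl alkene may be exchanged by secondary metathesis, styrene 10 may be consumed by self-metathesis to the stilbene, and turnover at the α-branched vinyl group may be sluggish. The fallback avoids metathesis altogether, sets out from 6 and 9, and comes back to the route at 12.
- Aryl partner: Baeyer–Villiger oxidation of 9 (mCPBA, CH2Cl2) gives 3,4-bis(benzyloxy)-5-methoxyphenyl formate F4, which is not isolated. Methanolysis (K2CO3, MeOH) gives 3,4-bis(benzyloxy)-5-methoxyphenol F5, and triflation (Tf2O, pyridine, CH2Cl2, 0 °C) gives 3,4-bis(benzyloxy)-5-methoxyphenyl trifluoromethanesulfonate F6.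
- Coupling: 9-BBN (THF, rt) hydroborates only the terminal vinyl group of 6 and gives the B-alkyl-9-borabicyclo[3.3.1]nonane adduct of 6 F7, which is not isolated. B-alkyl Suzuki–Miyaura coupling with F6 (Pd(dppf)Cl2, aqueous K3PO4, THF–DMF, 60 °C) gives (4R,6R)-4-[(E)-2-(4-benzyloxyphenyl)ethenyl]-6-[2-(3,4-bis(benzyloxy)-5-methoxyphenyl)ethyl]-2,2-di-tert-butyl-1,3,2-dioxasilinane F8.
- Return: hydrogenation of F8 under the conditions of step 7 gives 12.

Step 7. Hydrogenolysis of the two allylic C–O bonds may compete with alkene saturation and erode the diol, or debenzylation may stall. The fallback separates the two reductions, sets out from 11 and comes back to the route at 12. Diimide reduction (2-nitrobenzenesulfonylhydrazide, Et3N, CH2Cl2, rt), which cannot cleave C–O bonds, saturates both alkenes and gives (4S,6R)-4-[2-(4-benzyloxyphenyl)ethyl]-6-[2-(3,4-bis(benzyloxy)-5-methoxyphenyl)ethyl]-2,2-di-tert-butyl-1,3,2-dioxasilinane F9. Hydrogenolysis of the three benzyl ethers of this now non-allylic substrate (H2, Pd(OH)2/C, EtOAc–EtOH) then gives 12.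

**Further compounds**
F1 | step 3 | (E)-4-[4-(benzyloxy)phenyl]but-3-en-2-one | CC(=O)/C=C/c1ccc(OCc2ccccc2)cc1
F2 | step 3 | (1E,5S)-1-[4-(benzyloxy)phenyl]-5-hydroxyhepta-1,6-dien-3-one | C=C[C@@H](O)CC(=O)/C=C/c1ccc(OCc2ccccc2)cc1
F3 | step 3 | (1E,3R,5S)-1-[4-(benzyloxy)phenyl]hepta-1,6-diene-3,5-diol | C=C[C@@H](O)C[C@@H](O)/C=C/c1ccc(OCc2ccccc2)cc1
F4 | step 6 | 3,4-bis(benzyloxy)-5-methoxyphenyl formate | COc1cc(OC=O)cc(OCc2ccccc2)c1OCc1ccccc1
F5 | step 6 | 3,4-bis(benzyloxy)-5-methoxyphenol | COc1cc(O)cc(OCc2ccccc2)c1OCc1ccccc1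
F6 | step 6 | 3,4-bis(benzyloxy)-5-methoxyphenyl trifluoromethanesulfonate | COc1cc(OS(=O)(=O)C(F)(F)F)cc(OCc2ccccc2)c1OCc1ccccc1
F7 | step 6 | B-alkyl-9-borabicyclo[3.3.1]nonane adduct of 6 | C(C[C@@H]1C[C@H](/C=C/c2ccc(OCc3ccccc3)cc2)O[Si](C(C)(C)C)(C(C)(C)C)O1)B1C2CCCC1CCC2
F8 | step 6 | (4R,6R)-4-[(E)-2-(4-benzyloxyphenyl)ethenyl]-6-[2-(3,4-bis(benzyloxy)-5-methoxyphenyl)ethyl]-2,2-di-tert-butyl-1,3,2-dioxasilinane | COc1cc(CC[C@@H]2C[C@H](/C=C/c3ccc(OCc4ccccc4)cc3)O[Si](C(C)(C)C)(C(C)(C)C)O2)cc(OCc2ccccc2)c1OCc1ccccc1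
F9 | step 7 | (4S,6R)-4-[2-(4-benzyloxyphenyl)ethyl]-6-[2-(3,4-bis(benzyloxy)-5-methoxyphenyl)ethyl]-2,2-di-tert-butyl-1,3,2-dioxasilinane | COc1cc(CC[C@@H]2C[C@H](CCc3ccc(OCc4ccccc4)cc3)O[Si](C(C)(C)C)(C(C)(C)C)O2)cc(OCc2ccccc2)c1OCc1ccccc1
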